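in all of them: electrophile 49 mM; nucleophile 53.9 mM
- epsilon: free base 35 mM; protic impurity 9.8 mM; run made earlier
- gamma: free base 120 mM; protic impurity 9.8 mM; run made earlier
- Tuesday's: free base 24.0 mM; protic impurity 9.80 mM; time 3.0 h
- Friday's: free base 49.0 mM; protic impurity 9.80 mM; time 3.0 h
- Saturday's: free base 98.0 mM; protic impurity 9.80 mM; time 3.0 h

| run | time / h | electrophile / % | product / % |
|---|---|---|---|
| epsilon | 0.417 | 68.2 | 19.7 |
| epsilon | 1.00 | 46.6 | 32.0 |
| epsilon | 2.00 | 32.5 | 41.5 |
| epsilon | 3.00 | 26.5 | 46.1 |
| gamma | 0.833 | 50.9 | 29.5 |
| gamma | 1.50 | 37.3 | 38.4 |
| gamma | 2.50 | 27.7 | 45.5 |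
| gamma | 3.00 | 25.9 | 47.5 |

(each reading ± 0.3 percentage points)

- the numbers in the tables scatter with a standard deviation of 0.3 percentage points
- what has gone from electrophile into another species counts as reacted, even if it can come back

1. part of the electrophile that has reacted at the end, Tuesday's
2. part of the electrophile that has reacted at the end, Friday's
3. part of the electrophile that has reacted at the end, Saturday's
4. what raising the concentration of free base from its lowest to its highest value here does to the part of the electrophile that has reacted (changes below 5 percentage points count as none) (it falls / no change / it rises)

1. I began from a ratio of my own: the product made plus the protic impurity charged, as a fraction of the free base charged, which counts how often each base would have to serve if one base went to each.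

2. In the epsilon run, 68.2% of the electrophile stood at 0.417 h, with 19.7% as product and 12.1% unseen. That unseen part reached 21.4% at 1.00 h and 26.0% at 2.00 h. In the last hour of the epsilon run it gained 1.4 percentage points while product gained 4.6 points, so product took more than the unseen part over that stretch.

3. By the end, epsilon's demand in base turnovers was 0.925 and gamma's was 0.276, yet reacted electrophile read 73.5% and 74.1%, which are 0.6 points apart with a scatter of 0.3 points.

4. At epsilon's product share, Friday's demand came to 0.661 and Saturday's to 0.331, both inside the tested span, so I expected about 73.5% there. Tuesday's came to 1.35, above one turnover, and that gave me a warning but no number.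

5. The forecast said 67% (58% to 74%) for Tuesday's, 73.8% (72.5% to 75%) for Friday's and 74% (72.8% to 75.2%) for Saturday's, with the trend "it rises", and it wrote “Tuesday's is the doubtful one”.

6. Tuesday's gave 73.0%, Friday's 73.4% and Saturday's 74.0%, so the trend was "no change", a change of 0.98 points, and the forecast parted from the flask on Tuesday's. At the end of Tuesday's, 39.3% of the nucleophile charge stood as protonated nucleophile, and 23.2% of the free base charge had gone, a fraction of 23 against my demand of 1.35.

    electrophile + nucleophile → acid set free + product (k = 0.220 M⁻¹ min⁻¹)
    nucleophile + acid set free ⇌ protonated nucleophile, settled at all times (K = 1.70 × 10⁵ M⁻¹)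
    acid set free + free base ⇌ salt of the base, settled at all times (K = 5900 M⁻¹)
    protic impurity + free base → quenched reagent (k = 0.150 M⁻¹ min⁻¹)
    electrophile ⇌ dormant form (K = 0.980, k = 0.00650 min⁻¹)

7. For Saturday's read at 12 h, even the whole electrophile charge as product gives a demand of 0.600, inside epsilon's 0.925, so I expected no shortage of base. That flask gave 82.3% reacted, with 77% of the free base left.

The runs stem from a simulated flask from invented constants; noise was put on by code.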